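## Structural features

The target is a 7-deoxy 8-O-4' neolignan. Ring A (3,4,5-trimethoxyphenyl) carries the chain C7H2–C8H–C9H2OH, and C8 is joined through the ether oxygen O4' to ring B (2,6-dimethoxyphenyl with an allyl group para to O4'). No ring has to be built, since both arenes can be bought with all substituents in place. C8 is the only stereocentre and is (R) (priorities O4' > C9 > C7 > H). It has no neighbouring stereocentre to relay from, so its configuration must come from a reagent or catalyst. O4' is flanked by two ortho-methoxy groups, so the phenol of ring B is a hindered nucleophile. C8 as an electrophile would be secondary with the benzylic C7–H bonds next to it, so displacement at C8 competes with elimination into conjugation with ring A. The fragile groups are the allyl group (hydrogenation, ozonolysis, hydroboration, Heck coupling, migration to the propenyl isomer), the electron-rich rings, and C8–H once C9 is at carbonyl level. The real difficulty is therefore one bond and one centre: C8–O4', made with absolute control at C8 in the presence of the allyl group. The key step exploits the fact that C8 bears exactly one H, one aryloxy oxygen and one carbon (C9) that can sit at ester level. That is the pattern left when an ester-substituted carbene carbon inserts into an O–H bond, so C8–O4' and C8–H can be formed together on a planar C8 that has no leaving group.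

## Logic of the disconnections

8 to 6 (through 7). The two C9–H bonds are cut, taking the C9 carbinol back to a C9 methyl ester. The ester is what allows C8 to become a stabilised carbene carbon in the next cut. Nothing is gained in skeleton, but the key disconnection becomes possible. The forward reduction must not epimerise C8, which is α to a carbonyl in 6 and 7, and must leave the allyl group alone.

6 to 4 + 5. C8–O4' and C8–H are cut together. This is the key disconnection: the molecule falls into a ring-A three-carbon unit with C8 as a diazo carbon (4) and the intact ring-B phenol (5). The stereocentre is created in the union itself and not carried in from a chiral precursor. The gain is from a 24-carbon chiral ether to two achiral pieces, one of them commercial. The forward step needs a chiral catalyst that controls the face of proton delivery to C8. It also needs insertion into O4'–H to outrun hydride shift from C7 and carbene transfer to the allyl π bond. In one sentence, the route is the copper-catalysed enantioselective insertion of the carbene from 4 into the O–H bond of 5, which does not describe a displacement route.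

4 to 3. The C8=N2 unit is cut back to C8–H plus a C8-acetyl group. C8 of a simple ester is not acidic enough for direct diazo transfer, so the acetyl group activates C8 and leaves in the same operation. The forward step must cleave the acetyl group completely after the azide has added.

3 to 1 + 2. The C7–C8 bond is cut as an enolate alkylation, which reaches two commercial compounds. The forward step must give mono-C-alkylation with a very reactive benzylic bromide.

## Other disconnections considered

Alternative 1: This is the cut that comes to mind first, C8–O4' as an SN2 displacement with inversion. The forward key step would be a Mitsunobu etherification of 5 with methyl (S)-2-hydroxy-3-(3,4,5-trimethoxyphenyl)propanoate A1 to give 6, followed by the same reduction. A di-ortho-substituted phenol would have to attack a secondary carbon flanked by an ester and a benzylic CH2. Backside attack is slowed from both sides, while the activated intermediate can lose a C7 proton toward methyl (E)-3-(3,4,5-trimethoxyphenyl)acrylate A2. A slow displacement at an α-carbonyl centre also invites erosion of configuration. A1 is not a stock compound and needs its own asymmetric synthesis, so the route is longer. The chosen plan makes the same bond at an sp2 carbon with no leaving group and creates the centre catalytically.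

Alternative 2: The cut is the two C–H bonds at C7 and C8. The forward key step would be a carboxyl-directed asymmetric hydrogenation of (Z)-2-(4-allyl-2,6-dimethoxyphenoxy)-3-(3,4,5-trimethoxyphenyl)acrylic acid A3, reached from 5 by O-alkylation and aldol-type condensation. The monosubstituted alkene of the allyl group is an intrinsically better hydrogenation substrate than the trisubstituted enol-ether olefin. The expected product is therefore the propyl acid A4 and not the allyl compound. Ring B would have to carry a placeholder and receive the allyl group by cross-coupling afterwards, which costs at least two steps. The Z geometry of A3 would also have to be secured. The chosen key step uses no hydrogen and tolerates the allyl group.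

Alternative 3: The cut is C8–O4' in the allylic sense, with C9 carried as a vinyl carbon. The forward key step would be an iridium/phosphoramidite-catalysed branch-selective allylic etherification of the phenoxide of 5 with methyl (E)-4-(3,4,5-trimethoxyphenyl)but-2-en-1-yl carbonate A5, giving ether A6. Ozonolysis and reduction would then turn the vinyl group into C9H2OH. A6 holds two monosubstituted terminal alkenes, the C8 vinyl group and the ring-B allyl group, which oxidative cleavage cannot tell apart. Ring B would again need a masked allyl group. A5 itself takes several steps, and the allyl–iridium intermediate has acidic C7 hydrogens that open a diene-forming elimination. The plan would be roughly twice as long as the chosen one.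

Key step: step 3

Assumption: the target SMILES is read as the (R)-enantiomer at C8; atom labels follow neolignan usage as defined above.
Assumption: the sense of induction of the copper/spiro-bisoxazoline catalyst with this pair of partners has to be assigned on the first run; both ligand antipodes are accessible, and the one that delivers (R)-6 is meant wherever the ligand is named.

## Route

Step 1
Reactants: 1 methyl acetoacetate; 2 5-(bromomethyl)-1,2,3-trimethoxybenzene
Product: 3 methyl 2-acetyl-3-(3,4,5-trimethoxyphenyl)propanoate (racemic)
Conditions: K2CO3 (1.5 equiv), 1 (1.5 equiv), acetone, reflux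
Reagents that add atoms: none
Why: Acetoacetic ester alkylation; the soft, stabilised enolate of 1 should react at carbon with the benzylic bromide to form C7–C8, and the excess of 1 limits double alkylation. The stereocentre formed is lost in step 2 and needs no control.

Step 2
Reactants: 3 methyl 2-acetyl-3-(3,4,5-trimethoxyphenyl)propanoate
Product: 4 methyl 2-diazo-3-(3,4,5-trimethoxyphenyl)propanoate
Conditions: p-ABSA (1.2 equiv), DBU (1.5 equiv), MeCN, 0 °C to rt
Reagents that add atoms: p-ABSA (4-acetamidobenzenesulfonyl azide), CC(=O)Nc1ccc(cc1)S(=O)(=O)N=[N+]=[N-]
Why: Regitz diazo transfer with deacylation; the DBU enolate of 3 adds to the terminal nitrogen of the sulfonyl azide, and because C8 has no second hydrogen the sulfonamide nitrogen of the adduct takes over the acetyl group and releases the C8 diazo ester. This is the standard entry to α-alkyl-α-diazo esters from 2-alkyl acetoacetates.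

Step 3
Reactants: 4 methyl 2-diazo-3-(3,4,5-trimethoxyphenyl)propanoate; 5 4-allyl-2,6-dimethoxyphenol
Product: 6 methyl (R)-2-(4-allyl-2,6-dimethoxyphenoxy)-3-(3,4,5-trimethoxyphenyl)propanoate
Conditions: CuCl (5 mol%), (Sa,S,S)-7,7'-bis(4-phenyloxazolin-2-yl)-1,1'-spirobiindane (6 mol%), NaBArF (6 mol%), 5 Å MS, CH2Cl2, 25 °C; 5 (3 equiv, excess recovered), 4 added over 4 h
Reagents that add atoms: none
Why: The cationic Cu(I)/spiro-bisoxazoline complex should decompose 4 with loss of N2 to an electrophilic copper carbene centred on C8; O4' of 5 adds to this planar carbon to give a copper-bound oxonium ylide (copper enolate), and a 1,2-proton shift from O4' to C8 inside the chiral pocket completes a formal O–H insertion. The closest known reaction type is the Cu/spiro-bisoxazoline-catalysed enantioselective insertion of α-alkyl-α-diazo esters into phenol O–H bonds, known intermolecularly and, for β-aryl-α-diazopropanoates, intramolecularly. No ring is closed. The new stereocentre C8 is set under catalyst control in the proton-transfer step, because the ylide stays bound to copper (weakly coordinating BArF counter-ion, non-polar solvent) and is protonated on one face; no substrate stereocentre is involved. The step needs O–H insertion to win over the 1,2-hydride shift from C7, which is unimolecular and is therefore countered by a high concentration of 5 and by the choice of copper over rhodium. It also needs O–H insertion to win over carbene transfer to the allyl group and over insertion into water; the phenolic O–H is the most nucleophilic site of 5, the chain of 4 is too short for intramolecular attack on ring A, and molecular sieves remove water. Because C8 is attacked as an sp2 carbon without a leaving group, the two ortho-methoxy groups of 5 face no backside trajectory and there is no E2 channel.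

Step 4
Reactants: 6 methyl (R)-2-(4-allyl-2,6-dimethoxyphenoxy)-3-(3,4,5-trimethoxyphenyl)propanoate
Product: 8 (R)-2-(4-allyl-2,6-dimethoxyphenoxy)-3-(3,4,5-trimethoxyphenyl)propan-1-ol, via (R)-2-aryloxy-3-arylpropanal 7 (not isolated)
Conditions: LiAlH4 (1.0 equiv), THF, –20 to 0 °C; then H2O, aq NaOH
Reagents that add atoms: none
Why: Hydride reduction of an ester to the primary alcohol through the aldehyde; hydride delivery to the activated α-aryloxy carbonyl at low temperature should be much faster than enolisation, so C8 keeps its configuration, and the isolated allyl group and the aryl ethers are inert to LiAlH4.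

## Compound list

1 | methyl acetoacetate (methyl 3-oxobutanoate) | CC(=O)CC(=O)OC | starting material
2 | 5-(bromomethyl)-1,2,3-trimethoxybenzene (3,4,5-trimethoxybenzyl bromide) | COc1cc(CBr)cc(OC)c1OC | starting material
3 | methyl 2-acetyl-3-(3,4,5-trimethoxyphenyl)propanoate (racemic) | CC(=O)C(Cc1cc(OC)c(OC)c(OC)c1)C(=O)OC | intermediate
4 | methyl 2-diazo-3-(3,4,5-trimethoxyphenyl)propanoate | COC(=O)C(=[N+]=[N-])Cc1cc(OC)c(OC)c(OC)c1 | intermediate
5 | 4-allyl-2,6-dimethoxyphenol | C=CCc1cc(OC)c(O)c(OC)c1 | starting material
6 | methyl (R)-2-(4-allyl-2,6-dimethoxyphenoxy)-3-(3,4,5-trimethoxyphenyl)propanoate | C=CCc1cc(OC)c(O[C@@H](C(=O)OC)Cc2cc(OC)c(OC)c(OC)c2)c(OC)c1 | intermediate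
7 | (R)-2-(4-allyl-2,6-dimethoxyphenoxy)-3-(3,4,5-trimethoxyphenyl)propanal (not isolated) | C=CCc1cc(OC)c(O[C@@H](C=O)Cc2cc(OC)c(OC)c(OC)c2)c(OC)c1 | intermediate
8 | (R)-2-(4-allyl-2,6-dimethoxyphenoxy)-3-(3,4,5-trimethoxyphenyl)propan-1-ol | C=CCc1cc(OC)c(O[C@@H](CO)Cc2cc(OC)c(OC)c(OC)c2)c(OC)c1 | target

## Step count and least certain steps

Total step count: 4. Longest linear sequence: 4 (1 and 2 to 3, 4, 6, 8; 5 enters in step 3).

**Step 3 (key step).** Three processes can spoil it:
- The 1,2-hydride shift from C7 to the carbene carbon may outrun capture by the hindered O–H bond, because the shift gives a conjugated alkene and is intramolecular.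
- The ylide may leave copper before the proton shift, or the ortho-methoxy oxygens may bind copper and distort the pocket, so that enantioselectivity falls.
- Carbene transfer to the allyl π bond may take a share.

The fallback sets the stereocentre by a dynamic kinetic resolution and makes the C–O bond at a primary carbon. It sets out from 5 and 2 and comes back at 8. Compound 5 is O-alkylated with methyl bromoacetate (K2CO3, acetone, reflux) to methyl 2-(4-allyl-2,6-dimethoxyphenoxy)acetate F1. F1 is deprotonated with LDA (THF, –78 °C) and benzylated with 2 to racemic methyl 2-(4-allyl-2,6-dimethoxyphenoxy)-3-(3,4,5-trimethoxyphenyl)propanoate F2. DIBAL-H (toluene, –78 °C) takes F2 to racemic 2-(4-allyl-2,6-dimethoxyphenoxy)-3-(3,4,5-trimethoxyphenyl)propanal F3. F3 is hydrogenated with a RuCl2(chiral spiro diphosphine)(chiral 1,2-diamine) catalyst and KOtBu in iPrOH under H2, using the catalyst antipode that gives the (R)-alcohol. The base racemises C8 of F3 through the enolate while one enantiomer is reduced faster, and this outer-sphere catalyst type reduces C=O without touching isolated C=C, so 8 should result directly.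

**Step 2.** The acetyl transfer after azide addition may be incomplete, the enolate may couple with the diazo product, and 4 may lose nitrogen on acidic silica. The fallback brings in the two nitrogen atoms one at a time. It sets out from 3 and comes back at 4. Nitrosation of 3 with butyl nitrite and NaOMe in MeOH at 0 °C goes with loss of the acetyl group and gives methyl 2-(hydroxyimino)-3-(3,4,5-trimethoxyphenyl)propanoate F4. Hydrogenation (H2, Pd/C, MeOH, HCl) gives racemic methyl 2-amino-3-(3,4,5-trimethoxyphenyl)propanoate F5. Diazotisation of F5 with isoamyl nitrite and catalytic AcOH in CHCl3 at reflux gives 4.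

**Step 4.** Enolisation of the ester or of the transient aldehyde by basic aluminium alkoxides may erode the configuration at C8 before the second hydride arrives. The fallback passes through the carboxylate, which cannot be enolised under the conditions, and offers a point for enantiomeric enrichment. It sets out from 6 and comes back at 8. LiOH (THF/H2O, 0 °C) gives (R)-2-(4-allyl-2,6-dimethoxyphenoxy)-3-(3,4,5-trimethoxyphenyl)propanoic acid F6, which can be crystallised as a salt with a chiral amine if the enantiomeric purity from step 3 needs upgrading. Isobutyl chloroformate and N-methylmorpholine (THF, –15 °C) give the isobutyl carbonic mixed anhydride F7 (not isolated). NaBH4 in THF/H2O at 0 °C reduces F7 to 8 under nearly neutral conditions.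

**Step 1.** A second C-benzylation and O-benzylation of the enolate may compete, since the electron-rich benzylic bromide is very reactive. The fallback makes double alkylation impossible. It sets out from 1 and comes back at 3. Knoevenagel condensation of 1 with commercial 3,4,5-trimethoxybenzaldehyde (piperidine, AcOH, toluene, reflux with water removal) gives methyl 2-(3,4,5-trimethoxybenzylidene)-3-oxobutanoate F8. Hydrogenation of the conjugated C=C of F8 (H2, Pd/C, EtOAc) gives 3.

## Further compounds

F1 | step 3 | methyl 2-(4-allyl-2,6-dimethoxyphenoxy)acetate | C=CCc1cc(OC)c(OCC(=O)OC)c(OC)c1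
F2 | step 3 | methyl 2-(4-allyl-2,6-dimethoxyphenoxy)-3-(3,4,5-trimethoxyphenyl)propanoate (racemate) | C=CCc1cc(OC)c(OC(C(=O)OC)Cc2cc(OC)c(OC)c(OC)c2)c(OC)c1
F3 | step 3 | 2-(4-allyl-2,6-dimethoxyphenoxy)-3-(3,4,5-trimethoxyphenyl)propanal (racemate) | C=CCc1cc(OC)c(OC(C=O)Cc2cc(OC)c(OC)c(OC)c2)c(OC)c1
F4 | step 2 | methyl 2-(hydroxyimino)-3-(3,4,5-trimethoxyphenyl)propanoate | COC(=O)C(=NO)Cc1cc(OC)c(OC)c(OC)c1
F5 | step 2 | methyl 2-amino-3-(3,4,5-trimethoxyphenyl)propanoate (racemate) | COC(=O)C(N)Cc1cc(OC)c(OC)c(OC)c1
F6 | step 4 | (R)-2-(4-allyl-2,6-dimethoxyphenoxy)-3-(3,4,5-trimethoxyphenyl)propanoic acid | C=CCc1cc(OC)c(O[C@@H](C(=O)O)Cc2cc(OC)c(OC)c(OC)c2)c(OC)c1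
F7 | step 4 | (R)-2-(4-allyl-2,6-dimethoxyphenoxy)-3-(3,4,5-trimethoxyphenyl)propanoic isobutyl carbonic anhydride | C=CCc1cc(OC)c(O[C@@H](C(=O)OC(=O)OCC(C)C)Cc2cc(OC)c(OC)c(OC)c2)c(OC)c1
F8 | step 1 | methyl 2-(3,4,5-trimethoxybenzylidene)-3-oxobutanoate (E/Z mixture) | CC(=O)C(=Cc1cc(OC)c(OC)c(OC)c1)C(=O)OC
A1 | alternative 1 | methyl (S)-2-hydroxy-3-(3,4,5-trimethoxyphenyl)propanoate | O[C@H](C(=O)OC)Cc1cc(OC)c(OC)c(OC)c1
A2 | alternative 1 | methyl (E)-3-(3,4,5-trimethoxyphenyl)acrylate | COC(=O)/C=C/c1cc(OC)c(OC)c(OC)c1
A3 | alternative 2 | (Z)-2-(4-allyl-2,6-dimethoxyphenoxy)-3-(3,4,5-trimethoxyphenyl)acrylic acid | OC(=O)/C(Oc1c(OC)cc(CC=C)cc1OC)=C/c1cc(OC)c(OC)c(OC)c1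
A4 | alternative 2 | (R)-2-(2,6-dimethoxy-4-propylphenoxy)-3-(3,4,5-trimethoxyphenyl)propanoic acid | CCCc1cc(OC)c(O[C@@H](C(=O)O)Cc2cc(OC)c(OC)c(OC)c2)c(OC)c1
A5 | alternative 3 | methyl (E)-4-(3,4,5-trimethoxyphenyl)but-2-en-1-yl carbonate | COC(=O)OC/C=C/Cc1cc(OC)c(OC)c(OC)c1
A6 | alternative 3 | 5-allyl-1,3-dimethoxy-2-{[(2R)-1-(3,4,5-trimethoxyphenyl)but-3-en-2-yl]oxy}benzene | C=CCc1cc(OC)c(O[C@@H](C=C)Cc2cc(OC)c(OC)c(OC)c2)c(OC)c1
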